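**Retrosynthetic overview**
1. The C30 alcohol comes last, by reagent-controlled reduction of a β-keto lactone that is unmasked from a silyl enol ether.
2. Rings C, D and E (cyclopentane plus bicyclo[2.2.2]octane) form together at the end: an AB-ring iodide (18 non-hydrogen atoms) and a phthalide phenol (14, plus a silyl group) are joined by ortho-C-alkylation (dearomatization), and the resulting 6-alkyl-6-methylcyclohexa-2,4-dienone undergoes an intramolecular Diels–Alder reaction.
3. AB iodide: ring A (unsaturated ε-lactone) by ring-closing metathesis after lactol methylenation; the exocyclic methylene by selenoxide elimination; CH2I from a lactone carbonyl.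
4. Ring B with C9, C11 and C23: ester-tethered intramolecular Diels–Alder reaction of a trienyl citraconate, resolved as the acid.
5. Phthalide phenol: Diels–Alder/aromatization of a 1,3-bis(silyloxy)diene with a 4-silyloxybut-2-ynoate. Ring order: B, then A; separately arene and γ-lactone; finally C, D and E in one operation.

Notation: locants C1 to O31 are the positions of the non-hydrogen atoms of the target SMILES read from left to right (C2 = CMe2, C5 = ring-A carbonyl, C7=C8, C9 bears C10, C18 = ketone, C20 bears C21, C27 = γ-lactone carbonyl); ring B is C9–C11–C12–C13–C14–C23.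
Assumption: in step 5 the 1-phenylethylammonium salt of the wanted enantiomer is made the less soluble one by the choice of amine enantiomer.

This route is designed on paper; none of it has been run. The given target has ring A cis-fused to ring B (C10 methyl, H11 and H23 on one face), and the route is built for that configuration.

**Step 1**
Reactants: 1 methyl (E)-4-bromobut-2-enoate
Product: 2 methyl (E)-4-(diethoxyphosphoryl)but-2-enoate
Conditions: P(OEt)3, neat, 120 °C
Reagents that add atoms: triethyl phosphite, CCOP(OCC)OCC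
Why: Michaelis–Arbuzov reaction of the allylic bromide, which leaves the E double bond untouched.

**Step 2**
Reactants: 2 methyl (E)-4-(diethoxyphosphoryl)but-2-enoate; 3 methacrolein
Product: 5 methyl (2E,4E)-6-methylhepta-2,4,6-trienoate, via lithiated phosphonate 4 (not isolated)
Conditions: LiN(SiMe3)2, THF, −78 °C; then 3, −78 → 0 °C
Reagents that add atoms: none
Why: Vinylogous Horner–Wadsworth–Emmons olefination, which gives the new C11=C12 double bond E.

**Step 3**
Reactants: 5 methyl (2E,4E)-6-methylhepta-2,4,6-trienoate
Product: 6 (2E,4E)-6-methylhepta-2,4,6-trien-1-ol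
Conditions: i-Bu2AlH (2.2 equiv), CH2Cl2, −78 °C; aq. potassium sodium tartrate
Reagents that add atoms: none
Why: 1,2-Reduction of the conjugated ester to the primary allylic alcohol.

**Step 4**
Reactants: 6 (2E,4E)-6-methylhepta-2,4,6-trien-1-ol; 7 citraconic anhydride
Product: 9 rac-lactone acid (all-cis cycloadduct), via half ester 8 (not isolated)
Conditions: toluene, 60 °C; then BHT (5 mol %), 130 °C, sealed tube, 48 h; crystallization
Reagents that add atoms: none
Why: Alcoholysis opens the anhydride at the less hindered carbonyl (C22, next to C–H), and the ester-tethered intramolecular Diels–Alder reaction runs through the endo transition state that gives the cis-fused γ-lactone, so the Z dienophile (C8 cis to C22) and the E,E diene (C2 cis to C15) place all four carbon substituents on one face of ring B and set C9, C11 and C23 in relative terms.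

**Step 5**
Reactants: 9 rac-lactone acid
Product: 10 1-phenylethylammonium salt of the enantiomer with the target configuration
Conditions: 1-phenylethylamine (0.55 equiv, using the enantiomer that crystallizes with the wanted acid), acetone/EtOAc, crystallization (twice)
Reagents that add atoms: 1-phenylethylamine, CC(N)c1ccccc1
Why: Classical resolution by crystallization of one diastereomeric salt fixes the absolute configuration of C9, C11 and C23.

**Step 6**
Reactants: 10 1-phenylethylammonium salt
Product: 12 unsaturated bis-lactone, via free acid 11 (not isolated)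
Conditions: CF3SO3H (1.3 equiv), CH2Cl2, 0 °C → rt
Reagents that add atoms: none
Why: Acid-catalysed Markovnikov lactonization of the C8 acid onto the cis isopropenyl group builds the CMe2–O unit (C2) as a cis-fused γ-lactone without creating a stereocentre.

**Step 7**
Reactants: 12 unsaturated bis-lactone
Product: 13 saturated bis-lactone
Conditions: H2 (1 atm), 10% Pd/C, EtOAc, rt
Reagents that add atoms: none
Why: Catalytic hydrogenation of the only C=C bond (C12=C13) touches no stereocentre.

**Step 8**
Reactants: 13 saturated bis-lactone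
Product: 14 selenide acid
Conditions: PhSeSePh (0.6 equiv), NaBH4, DMF, 0 °C → rt; then 13, 120 °C; then 1 M HCl
Reagents that add atoms: diphenyl diselenide, c1ccc(cc1)[Se][Se]c1ccccc1
Why: SN2 opening of a γ-lactone at its primary O–CH2 carbon (C15) by benzeneselenolate; the other lactone has a tertiary alkyl C–O bond and cannot react this way.

**Step 9**
Reactants: 14 selenide acid
Product: 15 selenide alcohol
Conditions: BH3·SMe2, THF, 0 °C → rt; then MeOH
Reagents that add atoms: none
Why: Borane reduces the carboxylic acid (C22) chemoselectively in the presence of the hindered lactone.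

**Step 10**
Reactants: 15 selenide alcohol
Product: 17 methylene lactone alcohol, via selenoxide 16 (not isolated)
Conditions: 30% H2O2, pyridine, THF, 0 → 40 °C
Reagents that add atoms: none
Why: Selenoxide syn-elimination, where the only β-hydrogen is on C14, gives the exocyclic C14=C15 methylene and removes the C14 stereocentre.

**Step 11**
Reactants: 17 methylene lactone alcohol
Product: 18 lactol
Conditions: i-Bu2AlH (3 equiv), CH2Cl2, −78 °C; aq. potassium sodium tartrate
Reagents that add atoms: none
Why: Partial reduction of the hindered γ-lactone stops at the lactol (C8).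

**Step 12**
Reactants: 18 lactol
Product: 19 vinyl diol
Conditions: Ph3PCH3Br (5 equiv), KOtBu (4.8 equiv), THF, 0 → 50 °C
Reagents that add atoms: methyltriphenylphosphonium bromide, C[P+](c1ccccc1)(c1ccccc1)c1ccccc1.[Br-]
Why: Wittig methylenation of the open hydroxy-aldehyde form of the lactol gives the C9 vinyl group and frees the tertiary alcohol.

**Step 13**
Reactants: 19 vinyl diol
Product: 20 hydroxy iodide
Conditions: PPh3, imidazole, I2 (premixed), CH2Cl2, 0 °C → rt
Reagents that add atoms: iodine, II
Why: Appel iodination converts only the primary alcohol (C22); the tertiary alcohol does not react.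

**Step 14**
Reactants: 20 hydroxy iodide
Product: 21 acrylate
Conditions: acryloyl chloride, i-Pr2NEt, DMAP (cat.), CH2Cl2, 0 °C → rt
Reagents that add atoms: acryloyl chloride, C=CC(=O)Cl
Why: O-Acylation of the tertiary alcohol under amine conditions, which do not form an alkoxide that could displace the iodide.

**Step 15**
Reactants: 21 acrylate
Product: 22 AB iodide
Conditions: second-generation Grubbs catalyst RuCl2(=CHPh)(PCy3)(C21H26N2) (5 mol %), toluene (2 mM), 80 °C
Reagents that add atoms: none
Why: Ring-closing metathesis of acrylate and vinyl group closes ring A as the seven-membered unsaturated lactone, the ring enforcing the cis C7=C8 bond.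

**Step 16**
Reactants: 23 methyl propanoate (2 equiv)
Product: 24 methyl 2-methyl-3-oxopentanoate
Conditions: NaH, THF, reflux; then AcOH
Reagents that add atoms: none
Why: Claisen condensation of the ester with itself.

**Step 17**
Reactants: 24 methyl 2-methyl-3-oxopentanoate
Product: 25 methyl 2-methyl-3-(trimethylsilyloxy)pent-2-enoate
Conditions: Me3SiCl, Et3N, hexane, rt
Reagents that add atoms: chlorotrimethylsilane, C[Si](C)(C)Cl
Why: O-Silylation of the β-keto ester enol.

**Step 18**
Reactants: 25 methyl 2-methyl-3-(trimethylsilyloxy)pent-2-enoate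
Product: 27 1-methoxy-2-methyl-1,3-bis(trimethylsilyloxy)penta-1,3-diene, via lithium dienolate 26 (not isolated)
Conditions: LiN(i-Pr)2, THF, −78 °C; then Me3SiCl
Reagents that add atoms: chlorotrimethylsilane, C[Si](C)(C)Cl
Why: γ-Deprotonation and O-silylation give the electron-rich 1,3-bis(silyloxy)diene.

**Step 19**
Reactants: 28 prop-2-yn-1-ol
Product: 29 tert-butyldimethyl(prop-2-yn-1-yloxy)silane
Conditions: t-BuMe2SiCl, imidazole, CH2Cl2, rt
Reagents that add atoms: tert-butyldimethylsilyl chloride, CC(C)(C)[Si](C)(C)Cl
Why: Silyl protection of the primary alcohol.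

**Step 20**
Reactants: 29 tert-butyldimethyl(prop-2-yn-1-yloxy)silane
Product: 31 methyl 4-(tert-butyldimethylsilyloxy)but-2-ynoate, via lithium acetylide 30 (not isolated)
Conditions: n-BuLi, THF, −78 °C; then ClCO2Me
Reagents that add atoms: methyl chloroformate, COC(=O)Cl
Why: C-Acylation of the lithium acetylide.

**Step 21**
Reactants: 27 1-methoxy-2-methyl-1,3-bis(trimethylsilyloxy)penta-1,3-diene; 31 methyl 4-(tert-butyldimethylsilyloxy)but-2-ynoate
Product: 33 methyl 6-[(tert-butyldimethylsilyloxy)methyl]-2,4-dihydroxy-3,5-dimethylbenzoate, via cycloadduct 32 (not isolated)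
Conditions: toluene, 110 °C, 24 h; then 0.5 M HCl, THF, 0 °C
Reagents that add atoms: none
Why: Diels–Alder reaction in which the nucleophilic diene terminus bonds to the β-carbon of the ynoate (placing CH2O next to the C-methyl carbon and the ester next to the ketene-acetal carbon), followed by aromatization through loss of methanol.

**Step 22**
Reactants: 33 methyl 6-[(tert-butyldimethylsilyloxy)methyl]-2,4-dihydroxy-3,5-dimethylbenzoate
Product: 35 5,7-dihydroxy-4,6-dimethyl-2-benzofuran-1(3H)-one, via hydroxymethyl benzoate 34 (not isolated)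
Conditions: p-TsOH·H2O (cat.), MeOH, 50 °C
Reagents that add atoms: none
Why: Acidic desilylation and lactonization of the benzylic alcohol onto the neighbouring ester give the phthalide.

**Step 23**
Reactants: 35 5,7-dihydroxy-4,6-dimethyl-2-benzofuran-1(3H)-one
Product: 36 5-(benzyloxy)-7-hydroxy-4,6-dimethyl-2-benzofuran-1(3H)-one
Conditions: BnBr (1.05 equiv), K2CO3 (1.1 equiv), acetone, rt
Reagents that add atoms: benzyl bromide, BrCc1ccccc1
Why: Williamson etherification of the more acidic 5-OH, which is not hydrogen-bonded to the carbonyl as the 7-OH is.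

**Step 24**
Reactants: 36 5-(benzyloxy)-7-hydroxy-4,6-dimethyl-2-benzofuran-1(3H)-one
Product: 37 5-(benzyloxy)-4,6-dimethyl-7-(triisopropylsilyloxy)-2-benzofuran-1(3H)-one
Conditions: i-Pr3SiOSO2CF3, 2,6-lutidine, CH2Cl2, 0 °C → rt
Reagents that add atoms: triisopropylsilyl trifluoromethanesulfonate, CC(C)[Si](OS(=O)(=O)C(F)(F)F)(C(C)C)C(C)C
Why: O-Silylation of the chelated 7-OH with the reactive silyl triflate.

**Step 25**
Reactants: 37 5-(benzyloxy)-4,6-dimethyl-7-(triisopropylsilyloxy)-2-benzofuran-1(3H)-one
Product: 38 5-hydroxy-4,6-dimethyl-7-(triisopropylsilyloxy)-2-benzofuran-1(3H)-one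
Conditions: H2 (1 atm), 10% Pd/C, EtOAc, rt
Reagents that add atoms: none
Why: Hydrogenolysis of the benzyl ether frees the phenol that carries the nucleophilic C4 position (C20).

**Step 26**
Reactants: 38 5-hydroxy-4,6-dimethyl-7-(triisopropylsilyloxy)-2-benzofuran-1(3H)-one; 22 AB iodide
Product: 41 hexacyclic silyl enol ether, via sodium phenoxide 39 (not isolated), via dienone 40 (not isolated)
Conditions: NaH (1.0 equiv), toluene, 0 °C → rt; then 22 (0.9 equiv), 100 °C, 36 h; chromatography
Reagents that add atoms: none
Why: Ortho-C-alkylation of the sodium phenoxide in a non-polar solvent (alkylative dearomatization, C20 being favoured over C16 because C16 is buttressed by the OSi(i-Pr)3 group) gives dienone 40, whose intramolecular Diels–Alder reaction can only add C24 to the face of C14=C15 that carries C22 and C15 to C16, so C14, C16, C20 and C24 emerge as in the target; the alkylation has no facial bias at C20, so about half of the alkylated material is the C20 epimer of 40, which cannot reach this transition state and is removed by the chromatography.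

**Step 27**
Reactants: 41 hexacyclic silyl enol ether
Product: 42 β-keto lactone
Conditions: HF·pyridine, THF, 0 °C
Reagents that add atoms: none
Why: Acidic cleavage of the silyl enol ether gives the C30 ketone without retro-Claisen opening of the non-enolizable 1,3-diketone; C29 is left epimerizable.

**Step 28**
Reactants: 42 β-keto lactone
Product: 43 target CNP0295808.3
Conditions: (S)-2-methyl-CBS-oxazaborolidine (0.5 equiv), catecholborane (2 equiv), toluene, −78 → −40 °C; then MeOH, pH 7 buffer
Reagents that add atoms: none
Why: Corey–Bakshi–Shibata reduction in which the (S)-catalyst delivers hydride to the face of the C30 carbonyl that gives the 30R alcohol (C16 as large, C29 as small group), and because C29 epimerizes through the enol only the epimer with its lactone carbonyl anti to the incoming hydride is reduced (dynamic kinetic resolution), setting C29 and C30 cis as in the target while the C18 ketone (between two quaternary carbons) and the enoate stay intact.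

**Compound list**
1 | methyl (E)-4-bromobut-2-enoate | COC(=O)/C=C/CBr | starting material
2 | methyl (E)-4-(diethoxyphosphoryl)but-2-enoate | CCOP(=O)(OCC)C/C=C/C(=O)OC | intermediate
3 | methacrolein (2-methylprop-2-enal) | CC(=C)C=O | starting material
4 | lithiated phosphonate (lithium salt of 2, carbanion at C4) | [Li+].CCOP(=O)(OCC)[CH-]/C=C/C(=O)OC | intermediate
5 | methyl (2E,4E)-6-methylhepta-2,4,6-trienoate | COC(=O)/C=C/C=C/C(C)=C | intermediate
6 | (2E,4E)-6-methylhepta-2,4,6-trien-1-ol | OC/C=C/C=C/C(C)=C | intermediate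
7 | citraconic anhydride (3-methylfuran-2,5-dione) | CC1=CC(=O)OC1=O | starting material
8 | half ester: (Z)-2-methyl-4-oxo-4-{[(2E,4E)-6-methylhepta-2,4,6-trien-1-yl]oxy}but-2-enoic acid | OC(=O)/C(C)=C\C(=O)OC/C=C/C=C/C(C)=C | intermediate
9 | rac-lactone acid: racemic 7-methyl-1-oxo-6-(prop-1-en-2-yl)-1,3,3a,6,7,7a-hexahydro-2-benzofuran-7-carboxylic acid, cis-fused, with H3a, H6, H7a and the 7-methyl group on one face | CC(=C)[C@H]1C=C[C@H]2COC(=O)[C@H]2[C@@]1(C)C(=O)O.CC(=C)[C@@H]1C=C[C@@H]2COC(=O)[C@@H]2[C@]1(C)C(=O)O | intermediate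
10 | 1-phenylethylammonium salt of the enantiomer of 9 that has the target configuration at C9, C11 and C23 (hand of the amine not drawn, here or in step 5) | CC(=C)[C@H]1C=C[C@H]2COC(=O)[C@H]2[C@@]1(C)C(=O)[O-].CC([NH3+])c1ccccc1 | intermediate
11 | free acid of 10 (single enantiomer of 9) | CC(=C)[C@H]1C=C[C@H]2COC(=O)[C@H]2[C@@]1(C)C(=O)O | intermediate
12 | unsaturated bis-lactone: cyclohexene (C12=C13) with the γ-lactone C8(=O)–O–C2Me2 cis-fused at C9–C11 and the γ-lactone C22(=O)–O–C15H2 cis-fused at C23–C14, both on the face opposite to the C9 methyl | CC1(C)OC(=O)[C@@]2(C)[C@@H]1C=C[C@H]1COC(=O)[C@H]12 | intermediate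
13 | saturated bis-lactone (12 with C12–C13 single bond) | CC1(C)OC(=O)[C@@]2(C)[C@@H]1CC[C@H]1COC(=O)[C@H]12 | intermediate
14 | selenide acid: 3,3,7a-trimethyl-1-oxo-6-[(phenylselanyl)methyl]octahydro-2-benzofuran-7-carboxylic acid, all ring substituents other than the 7a-methyl on one face | CC1(C)OC(=O)[C@@]2(C)[C@@H]1CC[C@@H](C[Se]c1ccccc1)[C@H]2C(=O)O | intermediate
15 | selenide alcohol: 7-(hydroxymethyl)-3,3,7a-trimethyl-6-[(phenylselanyl)methyl]hexahydro-2-benzofuran-1(3H)-one, configuration as in 14 | CC1(C)OC(=O)[C@@]2(C)[C@@H]1CC[C@@H](C[Se]c1ccccc1)[C@H]2CO | intermediate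
16 | selenoxide of 15 | CC1(C)OC(=O)[C@@]2(C)[C@@H]1CC[C@@H](C[Se](=O)c1ccccc1)[C@H]2CO | intermediate
17 | methylene lactone alcohol: 7-(hydroxymethyl)-3,3,7a-trimethyl-6-methylidenehexahydro-2-benzofuran-1(3H)-one, cis-fused, CH2OH cis to the lactone carbonyl carbon | CC1(C)OC(=O)[C@@]2(C)[C@@H]1CCC(=C)[C@H]2CO | intermediate
18 | lactol: 7-(hydroxymethyl)-3,3,7a-trimethyl-6-methylideneoctahydro-2-benzofuran-1-ol (anomer mixture), otherwise as 17 | CC1(C)OC(O)[C@@]2(C)[C@@H]1CCC(=C)[C@H]2CO | intermediate
19 | vinyl diol: 2-[2-ethenyl-3-(hydroxymethyl)-2-methyl-4-methylidenecyclohexyl]propan-2-ol with CMe2OH, vinyl and CH2OH mutually cis, configuration at C9, C11, C23 as in 43 | CC(C)(O)[C@H]1CCC(=C)[C@@H](CO)[C@@]1(C)C=C | intermediate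
20 | hydroxy iodide: 2-[2-ethenyl-3-(iodomethyl)-2-methyl-4-methylidenecyclohexyl]propan-2-ol, configuration as in 19 | CC(C)(O)[C@H]1CCC(=C)[C@@H](CI)[C@@]1(C)C=C | intermediate
21 | acrylate: prop-2-enoate ester of the tertiary alcohol 20 | C=CC(=O)OC(C)(C)[C@H]1CCC(=C)[C@@H](CI)[C@@]1(C)C=C | intermediate
22 | AB iodide: 6-(iodomethyl)-1,1,5a-trimethyl-7-methylidene-5a,6,7,8,9,9a-hexahydro-2-benzoxepin-3(1H)-one, cis ring fusion, CH2I cis to C5 of the oxepinone, configuration at C9, C11, C23 as in 43 | CC1(C)OC(=O)C=C[C@@]2(C)[C@@H]1CCC(=C)[C@H]2CI | intermediate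
23 | methyl propanoate | CCC(=O)OC | starting material
24 | methyl 2-methyl-3-oxopentanoate (racemic) | CCC(=O)C(C)C(=O)OC | intermediate
25 | methyl 2-methyl-3-(trimethylsilyloxy)pent-2-enoate | CCC(O[Si](C)(C)C)=C(C)C(=O)OC | intermediate
26 | lithium dienolate of 25 | [Li+].[O-]C(OC)=C(C)C(O[Si](C)(C)C)=CC | intermediate
27 | 1-methoxy-2-methyl-1,3-bis(trimethylsilyloxy)penta-1,3-diene | COC(O[Si](C)(C)C)=C(C)C(O[Si](C)(C)C)=CC | intermediate
28 | prop-2-yn-1-ol | C#CCO | starting material
29 | tert-butyldimethyl(prop-2-yn-1-yloxy)silane | C#CCO[Si](C)(C)C(C)(C)C | intermediate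
30 | lithium acetylide of 29 | [Li+].[C-]#CCO[Si](C)(C)C(C)(C)C | intermediate
31 | methyl 4-(tert-butyldimethylsilyloxy)but-2-ynoate | COC(=O)C#CCO[Si](C)(C)C(C)(C)C | intermediate
32 | cycloadduct: methyl 2-[(tert-butyldimethylsilyloxy)methyl]-6-methoxy-3,5-dimethyl-4,6-bis(trimethylsilyloxy)cyclohexa-1,4-diene-1-carboxylate | COC(=O)C1=C(CO[Si](C)(C)C(C)(C)C)C(C)C(O[Si](C)(C)C)=C(C)C1(OC)O[Si](C)(C)C | intermediate
33 | methyl 6-[(tert-butyldimethylsilyloxy)methyl]-2,4-dihydroxy-3,5-dimethylbenzoate | COC(=O)c1c(O)c(C)c(O)c(C)c1CO[Si](C)(C)C(C)(C)C | intermediate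
34 | methyl 2,4-dihydroxy-6-(hydroxymethyl)-3,5-dimethylbenzoate | COC(=O)c1c(O)c(C)c(O)c(C)c1CO | intermediate
35 | 5,7-dihydroxy-4,6-dimethyl-2-benzofuran-1(3H)-one | Cc1c(O)c(C)c2COC(=O)c2c1O | intermediate
36 | 5-(benzyloxy)-7-hydroxy-4,6-dimethyl-2-benzofuran-1(3H)-one | Cc1c(OCc3ccccc3)c(C)c2COC(=O)c2c1O | intermediate
37 | 5-(benzyloxy)-4,6-dimethyl-7-(triisopropylsilyloxy)-2-benzofuran-1(3H)-one | Cc1c(OCc3ccccc3)c(C)c2COC(=O)c2c1O[Si](C(C)C)(C(C)C)C(C)C | intermediate
38 | 5-hydroxy-4,6-dimethyl-7-(triisopropylsilyloxy)-2-benzofuran-1(3H)-one | Cc1c(O)c(C)c2COC(=O)c2c1O[Si](C(C)C)(C(C)C)C(C)C | intermediate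
39 | sodium phenoxide of 38 | [Na+].Cc1c([O-])c(C)c2COC(=O)c2c1O[Si](C(C)C)(C(C)C)C(C)C | intermediate
40 | dienone: 38 dearomatized by C-alkylation at C4 of the phthalide (C20) with the CH2 group of 22, giving a 4,6-dimethyl-5-oxo-7-(triisopropylsilyloxy)-4,5-dihydrophthalide with C20 arranged as in 43 | CC1(C)OC(=O)C=C[C@@]2(C)[C@@H]1CCC(=C)[C@H]2C[C@@]3(C)C(=O)C(C)=C(O[Si](C(C)C)(C(C)C)C(C)C)C4=C3COC4=O | intermediate
41 | hexacyclic silyl enol ether: skeleton of 43 with C29=C30 and OSi(i-Pr)3 on C30; C9, C11, C14, C16, C20, C23, C24 as in 43 | CC1(C)OC(=O)C=C[C@@]2(C)[C@@H]1CC[C@]13C[C@]4(C)C(=O)[C@](C)(C[C@@H]21)[C@]31COC(=O)C1=C4O[Si](C(C)C)(C(C)C)C(C)C | intermediate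
42 | β-keto lactone: 43 with C30=O instead of C30H–OH (C29 epimerizable, drawn as in 43) | CC1(C)OC(=O)C=C[C@@]2(C)[C@@H]1CC[C@]13C[C@]4(C)C(=O)[C@](C)(C[C@@H]21)[C@]31COC(=O)[C@H]1C4=O | intermediate
43 | CNP0295808.3, (9R,11S,14S,16S,20R,23S,24R,29R,30R) in the locants defined above | CC1(C)OC(=O)C=C[C@@]2(C)[C@@H]1CC[C@]13C[C@]4(C)C(=O)[C@](C)(C[C@@H]21)[C@]31COC(=O)[C@H]1[C@H]4O | target

**Step count, longest linear sequence, risks**
Total: 28 steps. Longest linear sequence: 18 steps (1 → 43 through steps 1–15 and 26–28); the phenol branch (steps 16–25) runs in parallel.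

Step 4 is at risk on two counts: the anhydride may open at the wrong carbonyl, and the cycloaddition may favour the trans-fused lactone. The fallback sets out from 6 and makes the ring intermolecularly. Silylation (t-BuMe2SiCl, imidazole) gives trienyl silyl ether F1. Its Diels–Alder reaction with 7 (toluene, 80 °C, endo) gives anhydride adduct F2. Bu4NF/AcOH then frees the C15 alcohol, which opens the anhydride at the neighbouring C22 carbonyl, and the sequence comes back to the route at 9.

Step 26 can fail through O-alkylation or attack at C16, and even when it works about half of the alkylated material is the unproductive C20 epimer. The fallback sets out from 39 and 22 and replaces separation of that epimer by its recycling in the flask. Once the alkylation is complete, the mixture is irradiated at 365 nm in toluene at 100 °C, a wavelength the adduct 41 does not absorb. The epimeric dienone F3, which forms beside 40 in the alkylation, then opens electrocyclically to dienylketene F4. Thermal reclosure of the ketene returns both C20 epimers, and the sequence comes back to the route at 40, which is drained by cycloaddition to 41. This recycling does not cure O-alkylation or attack at C16.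

Step 28 can fail if the intrinsic preference of the cage for hydride attack from the side of the C18 carbonyl overrides the catalyst. The fallback sets out from 42 and replaces the chemical reductant by a screened ketoreductase (NADPH, glucose/glucose dehydrogenase recycling, pH 7 buffer with DMSO), the kind of enzyme that performs this reduction in the biosynthesis of related compounds. It comes back to the route at 43 and needs no compound beyond the list (none F0).

**Further compounds**
F1 | step 4 | tert-butyldimethylsilyl ether of 6 | CC(C)(C)[Si](C)(C)OC/C=C/C=C/C(C)=C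
F2 | step 4 | racemic endo Diels–Alder adduct of F1 and 7: cis-3-methyl-cyclohex-4-ene-1,2-dicarboxylic anhydride type, with the methyl on C9, isopropenyl on C11 and CH2OSi on C14, the last two ring substituents cis to the anhydride | CC(=C)[C@H]1C=C[C@@H](CO[Si](C)(C)C(C)(C)C)[C@H]2C(=O)OC(=O)[C@@]12C.CC(=C)[C@@H]1C=C[C@H](CO[Si](C)(C)C(C)(C)C)[C@@H]2C(=O)OC(=O)[C@]12C
F3 | step 26 | epimeric dienone: C20 epimer of 40 | CC1(C)OC(=O)C=C[C@@]2(C)[C@@H]1CCC(=C)[C@H]2C[C@]3(C)C(=O)C(C)=C(O[Si](C(C)C)(C(C)C)C(C)C)C4=C3COC4=O
F4 | step 26 | dienylketene from ring opening of F3 at C18–C20 (alkene geometry not specified) | CC1(C)OC(=O)C=C[C@@]2(C)[C@@H]1CCC(=C)[C@H]2CC(C)=C1COC(=O)C1=C(O[Si](C(C)C)(C(C)C)C(C)C)C(C)=C=O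
F0 | step 28 | none | none
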